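## Retrosynthetic overview

1. Target ⇐ its 9‑O‑MOM, 10‑H pterocarpan, by MOM‑directed lithiation/prenylation at C10 and MOM removal.
2. Ring C (O11–C11a) ⇐ a (3R)‑isoflavan, by anodic DDQ‑mediated benzylic C–H etherification; the cis ring fusion lets C6a fix C11a.
3. Ring B and C6a ⇐ an (R)‑1‑aryl‑3‑aryloxypropan‑2‑ol: triflate → phenonium 1,2‑aryl shift (inversion) → intramolecular Friedel–Crafts closure.
4. That alcohol ⇐ D‑ring aryllithium (from a 5‑bromo‑6,8‑bis(MOMO)‑2,2‑dimethylchromene) + the (R)‑glycidyl ether of 2,2‑dimethylchromen‑7‑ol. The only bought stereocentre is that of (R)‑glycidyl nosylate.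
5. Ring order: A‑pyran (bought in the chromenol) → D‑pyran (propargyl Claisen on the D fragment) → ring B → ring C.

Assumptions: pterocarpan numbering is used (O5, C6, C6a, C6b–C10a, O11, C11a). 2,2‑Dimethyl‑2H‑chromen‑7‑ol and 5‑bromo‑2,4‑dihydroxybenzaldehyde are taken as catalogue compounds. MOM = CH2OCH3.

## Route

**Step 1**
Reactants: 1, 5‑bromo‑2,4‑dihydroxybenzaldehyde
Product: 2, 5‑bromo‑2,4‑bis(methoxymethoxy)benzaldehyde
Conditions: MOMCl, NaH, DMF, 0 °C → rt
Reagents that add atoms: chloromethyl methyl ether, COCCl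
Why: O‑alkylation (MOM acetal protection) of both phenols masks them through the organolithium, cationic and oxidative steps and later supplies the directing group for C10 lithiation.

**Step 2**
Reactants: 2, 5‑bromo‑2,4‑bis(methoxymethoxy)benzaldehyde
Product: 3, 5‑bromo‑2,4‑bis(methoxymethoxy)phenol
Conditions: mCPBA, CH2Cl2, rt; then K2CO3, MeOH, 0 °C
Reagents that add atoms: mCPBA, O=C(OO)c1cccc(Cl)c1
Why: Dakin‑type Baeyer–Villiger oxidation, in which the electron‑rich aryl group migrates to give the aryl formate, and mild methanolysis frees the phenol that becomes the D‑ring pyran oxygen.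

**Step 3**
Reactants: 3, 5‑bromo‑2,4‑bis(methoxymethoxy)phenol; 4, 3‑chloro‑3‑methylbut‑1‑yne
Product: 5, 1‑bromo‑2,4‑bis(methoxymethoxy)‑5‑[(2‑methylbut‑3‑yn‑2‑yl)oxy]benzene
Conditions: DBU, CuCl2 (1 mol %), MeCN, 0 °C
Reagents that add atoms: 3‑chloro‑3‑methylbut‑1‑yne (4), C#CC(C)(C)Cl
Why: Cu‑catalysed O‑propargylation of the phenoxide with the tertiary propargylic chloride gives the aryl 1,1‑dimethylpropargyl ether.

**Step 4**
Reactants: 5, the aryl 1,1‑dimethylpropargyl ether
Product: 6, 5‑bromo‑6,8‑bis(methoxymethoxy)‑2,2‑dimethyl‑2H‑chromene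
Conditions: o‑xylene, 140 °C
Reagents that add atoms: none
Why: Aromatic propargyl Claisen rearrangement to the only free ortho carbon, then [1,5]‑H shift and oxa‑6π electrocyclisation, gives the D‑ring 2,2‑dimethylchromene regiospecifically.

**Step 5**
Reactants: 7, 2,2‑dimethyl‑2H‑chromen‑7‑ol; 8, (R)‑glycidyl 3‑nitrobenzenesulfonate
Product: 9, (R)‑2,2‑dimethyl‑7‑(oxiran‑2‑ylmethoxy)‑2H‑chromene
Conditions: K2CO3, acetone, reflux
Reagents that add atoms: (R)‑glycidyl nosylate (8), O=S(=O)(OC[C@H]1CO1)c1cccc([N+](=O)[O-])c1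
Why: SN2 O‑alkylation at the sulfonate‑bearing CH2 leaves the epoxide stereocentre untouched, so the bought (R) centre is carried into 9.

**Step 6**
Reactants: 6, the bromochromene; 9, the (R)‑glycidyl ether
Product: 10, (2R)‑1‑[6,8‑bis(methoxymethoxy)‑2,2‑dimethyl‑2H‑chromen‑5‑yl]‑3‑[(2,2‑dimethyl‑2H‑chromen‑7‑yl)oxy]propan‑2‑ol
Conditions: 6, t‑BuLi, THF, −78 °C; then 9, BF3·OEt2, −78 °C
Reagents that add atoms: none
Why: Br/Li exchange then BF3‑assisted SN2 opening of the epoxide at its terminal CH2 joins the hindered D ring without touching the stereocentre.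

**Step 7**
Reactants: 10, the (2R)‑alcohol
Product: 11, (3R)‑3‑[6,8‑bis(methoxymethoxy)‑2,2‑dimethyl‑2H‑chromen‑5‑yl]‑8,8‑dimethyl‑3,4‑dihydro‑2H,8H‑pyrano[3,2‑g]chromene (the (3R)‑isoflavan)
Conditions: Tf2O, 2,6‑di‑tert‑butyl‑4‑methylpyridine, CH2Cl2, −78 °C; then HFIP, −78 → 0 °C
Reagents that add atoms: none
Why: Proposed new method: triflation triggers anti ipso‑participation of the o,p‑dioxygenated D ring (phenonium ion, inversion at the carbinol carbon), and the tethered chromenyl ether then attacks the former benzylic CH2 through its C6 (para to the pyran oxygen) in a favoured six‑membered Friedel–Crafts closure, so the epoxide‑derived C–O centre becomes the (3R) C–aryl centre (= 6aR); the closest known chemistry is the stereospecific phenonium 1,2‑aryl shift of β‑aryl sulfonates and HFIP‑promoted arene trapping of phenonium ions.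

**Step 8**
Reactants: 11, the (3R)‑isoflavan
Product: 12, (6aR,11aR)‑9‑(methoxymethoxy)pterocarpan with 2,2‑dimethylpyran rings fused at C2–C3 (O on C3) and C7–C8 (O on C8), i.e. the 10‑desprenyl 9‑O‑MOM ether of the target
Conditions: DDQ (20 mol %), 2,6‑lutidine, H2O (3 equiv), LiClO4, MeCN/HFIP 9:1, graphite‑felt anode | Pt cathode (divided cell), +0.85 V vs Ag/AgCl, 2.2 F/mol, rt
Reagents that add atoms: none
Why: Proposed new method: anodically regenerated DDQ abstracts hydride from C4 (aligned with the dioxygenated A ring, whereas the C3–H of the di‑ortho‑substituted D ring lies in that ring's plane), and the 2′‑OMOM oxygen traps the p‑alkoxybenzyl cation on the face of the C3 aryl group and sheds MOM, so C6a dictates the cis fusion (11aR); the closest known reactions are the DDQ oxidative cyclisation of 2′‑hydroxyisoflavans to pterocarpans and DDQ‑mediated indirect electrolysis.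

**Step 9**
Reactants: 12, the 9‑O‑MOM pterocarpan; 13, prenyl bromide (1‑bromo‑3‑methylbut‑2‑ene)
Product: 14, (6aR,11aR)‑9‑(methoxymethoxy)‑10‑(3‑methylbut‑2‑enyl) analogue of 12 (the 9‑O‑MOM ether of the target)
Conditions: n‑BuLi, TMEDA, THF, −40 °C; CuBr·SMe2; then 13, −40 → 0 °C
Reagents that add atoms: prenyl bromide (13), CC(C)=CCBr
Why: Directed ortho‑metalation at C10 (the only D‑ring C–H, flanked by OMOM and O11), then copper‑mediated SN2 allylation, installs the linear prenyl group.

**Step 10**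
Reactants: 14, the 9‑O‑MOM ether of the target
Product: 15, lespecyrtin E4, (6aR,11aR)
Conditions: 3 M HCl, MeOH/THF, 40 °C
Reagents that add atoms: none
Why: Acid‑catalysed acetal hydrolysis removes the MOM group; dilute acid leaves the chromenes and prenyl group intact, and any reversible C11a–O11 ionisation can only reclose to the cis‑fused ring, so C6a and C11a are kept.

## Compound list

1 | 5‑bromo‑2,4‑dihydroxybenzaldehyde | O=Cc1cc(Br)c(O)cc1O | starting material
2 | 5‑bromo‑2,4‑bis(methoxymethoxy)benzaldehyde | O=Cc1cc(Br)c(OCOC)cc1OCOC | intermediate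
3 | 5‑bromo‑2,4‑bis(methoxymethoxy)phenol | Oc1cc(Br)c(OCOC)cc1OCOC | intermediate
4 | 3‑chloro‑3‑methylbut‑1‑yne | C#CC(C)(C)Cl | starting material
5 | 1‑bromo‑2,4‑bis(methoxymethoxy)‑5‑[(2‑methylbut‑3‑yn‑2‑yl)oxy]benzene | C#CC(C)(C)Oc1cc(Br)c(OCOC)cc1OCOC | intermediate
6 | 5‑bromo‑6,8‑bis(methoxymethoxy)‑2,2‑dimethyl‑2H‑chromene | CC1(C)C=Cc2c(Br)c(OCOC)cc(OCOC)c2O1 | intermediate
7 | 2,2‑dimethyl‑2H‑chromen‑7‑ol | CC1(C)C=Cc2ccc(O)cc2O1 | starting material
8 | (R)‑glycidyl 3‑nitrobenzenesulfonate | O=S(=O)(OC[C@H]1CO1)c1cccc([N+](=O)[O-])c1 | starting material (chiral)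
9 | (R)‑2,2‑dimethyl‑7‑(oxiran‑2‑ylmethoxy)‑2H‑chromene | CC1(C)C=Cc2ccc(OC[C@H]3CO3)cc2O1 | intermediate
10 | (2R)‑1‑[6,8‑bis(MOMO)‑2,2‑dimethyl‑2H‑chromen‑5‑yl]‑3‑[(2,2‑dimethyl‑2H‑chromen‑7‑yl)oxy]propan‑2‑ol | CC1(C)C=Cc2ccc(OC[C@H](O)Cc3c(OCOC)cc(OCOC)c4OC(C)(C)C=Cc34)cc2O1 | intermediate
11 | (3R)‑3‑[6,8‑bis(MOMO)‑2,2‑dimethyl‑2H‑chromen‑5‑yl]‑8,8‑dimethyl‑3,4‑dihydro‑2H,8H‑pyrano[3,2‑g]chromene | CC1(C)C=Cc2cc3C[C@H](c4c(OCOC)cc(OCOC)c5OC(C)(C)C=Cc45)COc3cc2O1 | intermediate
12 | (6aR,11aR)‑9‑O‑MOM‑10‑desprenyl‑lespecyrtin E4 | c1c(OCOC)c2c(c3c1O[C@H]1c4cc5c(cc4OC[C@@H]31)OC(C)(C)C=C5)C=CC(C)(C)O2 | intermediate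
13 | prenyl bromide | CC(C)=CCBr | starting material
14 | (6aR,11aR)‑9‑O‑MOM‑lespecyrtin E4 | CC(C)=CCc1c(OCOC)c2c(c3c1O[C@H]1c4cc5c(cc4OC[C@@H]31)OC(C)(C)C=C5)C=CC(C)(C)O2 | intermediate
15 | lespecyrtin E4 | CC(C)=CCc1c(O)c2c(c3c1O[C@H]1c4cc5c(cc4OC[C@@H]31)OC(C)(C)C=C5)C=CC(C)(C)O2 | target

## Step count and risks

Total steps: 10. Longest linear sequence: 9 (steps 1–4, then 6–10).

Steps most likely to fail:

1. **Step 7 (proposed new phenonium shift / Friedel–Crafts).** Risks: the 2′‑OMOM oxygen may cyclise onto the activated carbon (2‑substituted dihydrobenzofuran), or closure may give the five‑membered ring. Fallback (known chemistry): set C6a by the Et3Al‑promoted semipinacol 1,2‑aryl shift. The sequence is 7 + methyl (S)‑glycidate → methyl (S)‑2‑hydroxy‑3‑aryloxypropanoate → mesylate → DIBAL, then the aryllithium from 6 → β‑mesyloxy benzylic alcohol. Et3Al then gives the α‑aryl aldehyde with inversion, which closes onto the chromenyl ring to the isoflavan‑4‑ol with the same C3 configuration. Ring C is then closed with acid instead of by step 8.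

2. **Step 8 (proposed new anodic DDQ‑mediated C–H etherification).** Risks: E1 loss to the isoflav‑3‑ene, over‑oxidation of 12 to the pterocarpene, or oxidation of the electron‑rich D ring. Fallback (known chemistry, two separate operations): stoichiometric DDQ in CH2Cl2/MeOH to trap the C4 cation as the 4‑methoxyisoflavan, then acid‑mediated MOM‑deprotective closure of the kind used for isoflavan‑4‑ols. This gives the free 9‑OH pterocarpan, which takes the Claisen prenylation below.

3. **Step 9 (C10 lithiation/prenylation).** Risk: competing lithiation at C4 of ring A, between O5 and the pyran oxygen. Fallback: remove the MOM group first, make the 9‑O‑(1,1‑dimethylallyl) ether (Pd(PPh3)4, tert‑butyl 2‑methylbut‑3‑en‑2‑yl carbonate), and run an aromatic Claisen rearrangement (PhNEt2, 120 °C). This can only deliver the prenyl group to C10 and ends under neutral conditions.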